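**Assumption:** read from the SMILES, the ring carbons are (2R,3R), which is 2,3-cis, and the side-chain carbinol is (S); benzofuran numbering (O1, C2, C3, C5) is used throughout.

## Retrosynthetic overview

1. Target 24 comes from allylic alcohol 23 (MnO2). The two esters are put on one after the other: isovalerate on C3–OH, then senecioate on the (S)-carbinol made by asymmetric transfer hydrogenation of the 5-acetyl group.
2. The dihydrofuran ring is the only ring formed (the benzene ring is bought). It closes by intramolecular SNAr of the C2 hydroxyl onto the aryl fluoride para to the acetyl group (O1–C7a bond), so no stereocentre is touched.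
3. The C(=CH2)CH2OH unit comes from a vinyl group: hydroboration/oxidation, aldehyde, Mannich α-methylenation, 1,2-reduction.
4. Key C2–C3 bond: Brown (Z)-γ-alkoxyallylboration of aldehyde 4 (fragment 1) with the borane from allyl MOM ether 6 (fragment 2); this sets both ring stereocentres syn.
5. Aldehyde 4 comes from 3'-bromo-4'-fluoroacetophenone 1 (ketal, Br/Mg exchange, DMF).

## Route

Step 1
Reactants: 1 1-(3-bromo-4-fluorophenyl)ethan-1-one
Product: 2 2-(3-bromo-4-fluorophenyl)-2-methyl-1,3-dioxolane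
Conditions: ethylene glycol, p-toluenesulfonic acid monohydrate (cat.), toluene, reflux, Dean–Stark
Reagents that add atoms: ethylene glycol (OCCO)
Why: Acid-catalysed ketalisation with water removal masks the methyl ketone for the organometallic steps that follow.

Step 2
Reactants: 2 2-(3-bromo-4-fluorophenyl)-2-methyl-1,3-dioxolane
Product: 4 2-fluoro-5-(2-methyl-1,3-dioxolan-2-yl)benzaldehyde, via aryl Grignard reagent 3 (not isolated)
Conditions: i-PrMgCl·LiCl, THF, −15 → 0 °C; DMF, 0 °C → rt; aq. NH4Cl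
Reagents that add atoms: N,N-dimethylformamide (CN(C)C=O)
Why: Bromine–magnesium exchange is fast at the bromide ortho to fluorine and spares the ketal and the C–F bond; Bouveault formylation with DMF then gives the aldehyde.

Step 3
Reactants: 5 prop-2-en-1-ol (allyl alcohol)
Product: 6 3-(methoxymethoxy)prop-1-ene
Conditions: MOMCl, i-Pr2NEt, CH2Cl2, 0 °C → rt
Reagents that add atoms: chloromethyl methyl ether (COCCl)
Why: Williamson-type O-alkylation of a primary alcohol with an α-chloro ether (MOM protection).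

Step 4
Reactants: 6 3-(methoxymethoxy)prop-1-ene (fragment 2); 4 2-fluoro-5-(2-methyl-1,3-dioxolan-2-yl)benzaldehyde (fragment 1)
Product: 9 (1R,2R)-1-[2-fluoro-5-(2-methyl-1,3-dioxolan-2-yl)phenyl]-2-(methoxymethoxy)but-3-en-1-ol, via alkoxyallyllithium 7 (not isolated), via alkoxyallylborane 8 (not isolated)
Conditions: 6, sec-BuLi, THF, −78 °C; (−)-Ipc2BOMe [from (+)-α-pinene], −78 °C; BF3·OEt2; then 4, −78 °C, 3 h; NaOH, H2O2, 0 °C → rt
Reagents that add atoms: none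
Why: Brown asymmetric alkoxyallylboration (carbonyl allylation): the Z-γ-alkoxyallylborane reacts through a chair Zimmerman–Traxler transition state to give the syn 1,2-diol monoether, and the isopinocampheyl groups direct attack to the Si face of the aldehyde, setting (1R,2R), the future C3 and C2.

Step 5
Reactants: 9 (1R,2R)-1-[2-fluoro-5-(2-methyl-1,3-dioxolan-2-yl)phenyl]-2-(methoxymethoxy)but-3-en-1-ol
Product: 10 tert-butyl{[(1R,2R)-1-[2-fluoro-5-(2-methyl-1,3-dioxolan-2-yl)phenyl]-2-(methoxymethoxy)but-3-en-1-yl]oxy}dimethylsilane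
Conditions: TBSCl, imidazole, 4-(dimethylamino)pyridine (cat.), DMF, rt → 40 °C
Reagents that add atoms: tert-butyldimethylsilyl chloride (CC(C)(C)[Si](C)(C)Cl)
Why: Silylation of the benzylic alcohol prevents lactol formation and over-oxidation in the chain-extension steps.

Step 6
Reactants: 10 tert-butyl{[(1R,2R)-1-[2-fluoro-5-(2-methyl-1,3-dioxolan-2-yl)phenyl]-2-(methoxymethoxy)but-3-en-1-yl]oxy}dimethylsilane
Product: 12 (3R,4R)-4-{[tert-butyl(dimethyl)silyl]oxy}-4-[2-fluoro-5-(2-methyl-1,3-dioxolan-2-yl)phenyl]-3-(methoxymethoxy)butan-1-ol, via alkyl-9-BBN adduct 11 (not isolated)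
Conditions: 9-BBN, THF, 0 °C → rt; NaOH, H2O2, 0 °C
Reagents that add atoms: hydrogen peroxide (OO)
Why: Anti-Markovnikov hydroboration of the monosubstituted alkene with bulky 9-BBN, then oxidation, places the hydroxyl on the terminal carbon without touching a stereocentre.

Step 7
Reactants: 12 (3R,4R)-4-{[tert-butyl(dimethyl)silyl]oxy}-4-[2-fluoro-5-(2-methyl-1,3-dioxolan-2-yl)phenyl]-3-(methoxymethoxy)butan-1-ol
Product: 13 (3R,4R)-4-{[tert-butyl(dimethyl)silyl]oxy}-4-[2-fluoro-5-(2-methyl-1,3-dioxolan-2-yl)phenyl]-3-(methoxymethoxy)butanal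
Conditions: Dess–Martin periodinane, NaHCO3, CH2Cl2, 0 °C → rt
Reagents that add atoms: none
Why: Buffered Dess–Martin oxidation gives the aldehyde without eliminating the β-alkoxy group.

Step 8
Reactants: 13 (3R,4R)-4-{[tert-butyl(dimethyl)silyl]oxy}-4-[2-fluoro-5-(2-methyl-1,3-dioxolan-2-yl)phenyl]-3-(methoxymethoxy)butanal
Product: 15 (3R,4R)-4-{[tert-butyl(dimethyl)silyl]oxy}-4-[2-fluoro-5-(2-methyl-1,3-dioxolan-2-yl)phenyl]-3-(methoxymethoxy)-2-methylidenebutanal, via Mannich base 14 (not isolated)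
Conditions: dimethylmethyleneiminium iodide (Eschenmoser's salt), Et3N, CH2Cl2, rt
Reagents that add atoms: dimethylmethyleneiminium iodide (C=[N+](C)C.[I-])
Why: Mannich reaction of the aldehyde enol with the iminium salt and loss of dimethylamine (Eschenmoser methylenation) installs the exo-methylene; the adjacent stereocentre is β to the carbonyl and cannot epimerise.

Step 9
Reactants: 15 (3R,4R)-4-{[tert-butyl(dimethyl)silyl]oxy}-4-[2-fluoro-5-(2-methyl-1,3-dioxolan-2-yl)phenyl]-3-(methoxymethoxy)-2-methylidenebutanal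
Product: 16 (3R,4R)-4-{[tert-butyl(dimethyl)silyl]oxy}-4-[2-fluoro-5-(2-methyl-1,3-dioxolan-2-yl)phenyl]-3-(methoxymethoxy)-2-methylidenebutan-1-ol
Conditions: NaBH4, CeCl3·7H2O, MeOH, −40 → 0 °C
Reagents that add atoms: none
Why: Luche reduction gives clean 1,2-reduction of the 2-substituted acrolein, parking the enal as an allylic alcohol through the acid and base steps ahead.

Step 10
Reactants: 16 (3R,4R)-4-{[tert-butyl(dimethyl)silyl]oxy}-4-[2-fluoro-5-(2-methyl-1,3-dioxolan-2-yl)phenyl]-3-(methoxymethoxy)-2-methylidenebutan-1-ol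
Product: 17 1-{4-fluoro-3-[(1R,2R)-1,2-dihydroxy-3-(hydroxymethyl)but-3-en-1-yl]phenyl}ethan-1-one
Conditions: 3 M HCl (aq), MeOH/THF, 45 °C
Reagents that add atoms: water (O)
Why: Acid hydrolysis removes the dioxolane, the MOM acetal and the benzylic silyl ether in one operation, and no C–O bond at a stereocentre is broken.

Step 11
Reactants: 17 1-{4-fluoro-3-[(1R,2R)-1,2-dihydroxy-3-(hydroxymethyl)but-3-en-1-yl]phenyl}ethan-1-one
Product: 18 1-[(2R,3R)-3-hydroxy-2-(3-hydroxyprop-1-en-2-yl)-2,3-dihydro-1-benzofuran-5-yl]ethan-1-one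
Conditions: KOtBu (1.5 equiv), THF/DMF (4:1), 0 °C → rt
Reagents that add atoms: none
Why: Intramolecular SNAr: the C2 alkoxide displaces fluoride para to the acetyl group to close the five-membered ring (the other two alkoxides would need a four- or seven-membered ring), and because only the O–aryl bond forms, the syn diol becomes the 2,3-cis ring.

Step 12
Reactants: 18 1-[(2R,3R)-3-hydroxy-2-(3-hydroxyprop-1-en-2-yl)-2,3-dihydro-1-benzofuran-5-yl]ethan-1-one
Product: 19 1-[(2R,3R)-2-(3-{[tert-butyl(dimethyl)silyl]oxy}prop-1-en-2-yl)-3-hydroxy-2,3-dihydro-1-benzofuran-5-yl]ethan-1-one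
Conditions: TBSCl (1.05 equiv), imidazole, CH2Cl2, 0 °C
Reagents that add atoms: tert-butyldimethylsilyl chloride (CC(C)(C)[Si](C)(C)Cl)
Why: Selective silylation of the unhindered primary allylic hydroxyl over the hindered secondary benzylic one.

Step 13
Reactants: 19 1-[(2R,3R)-2-(3-{[tert-butyl(dimethyl)silyl]oxy}prop-1-en-2-yl)-3-hydroxy-2,3-dihydro-1-benzofuran-5-yl]ethan-1-one
Product: 20 (2R,3R)-5-acetyl-2-(3-{[tert-butyl(dimethyl)silyl]oxy}prop-1-en-2-yl)-2,3-dihydro-1-benzofuran-3-yl 3-methylbutanoate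
Conditions: 3-methylbutanoic anhydride, Et3N, 4-(dimethylamino)pyridine (cat.), CH2Cl2, 0 °C → rt
Reagents that add atoms: 3-methylbutanoic anhydride (CC(C)CC(=O)OC(=O)CC(C)C)
Why: Nucleophile-catalysed O-acylation of the only free hydroxyl installs the isovalerate with retention at C3.

Step 14
Reactants: 20 (2R,3R)-5-acetyl-2-(3-{[tert-butyl(dimethyl)silyl]oxy}prop-1-en-2-yl)-2,3-dihydro-1-benzofuran-3-yl 3-methylbutanoate
Product: 21 (2R,3R)-2-(3-{[tert-butyl(dimethyl)silyl]oxy}prop-1-en-2-yl)-5-[(1S)-1-hydroxyethyl]-2,3-dihydro-1-benzofuran-3-yl 3-methylbutanoate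
Conditions: RuCl[(S,S)-TsDPEN](p-cymene) (2 mol%), HCO2H/Et3N (5:2), CH2Cl2, 30 °C
Reagents that add atoms: none
Why: Noyori asymmetric transfer hydrogenation: the (S,S)-TsDPEN ruthenium hydride reduces the aryl methyl ketone to the (S)-carbinol under catalyst control, leaving alkene, ester and silyl ether untouched.

Step 15
Reactants: 21 (2R,3R)-2-(3-{[tert-butyl(dimethyl)silyl]oxy}prop-1-en-2-yl)-5-[(1S)-1-hydroxyethyl]-2,3-dihydro-1-benzofuran-3-yl 3-methylbutanoate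
Product: 22 (1S)-1-[(2R,3R)-2-(3-{[tert-butyl(dimethyl)silyl]oxy}prop-1-en-2-yl)-3-[(3-methylbutanoyl)oxy]-2,3-dihydro-1-benzofuran-5-yl]ethyl 3-methylbut-2-enoate
Conditions: 3-methylbut-2-enoic acid, DCC, 4-(dimethylamino)pyridine (cat.), CH2Cl2, 0 °C → rt
Reagents that add atoms: 3-methylbut-2-enoic acid (CC(C)=CC(=O)O)
Why: Steglich esterification acylates the benzylic alcohol on oxygen, so the (S) configuration is retained.

Step 16
Reactants: 22 (1S)-1-[(2R,3R)-2-(3-{[tert-butyl(dimethyl)silyl]oxy}prop-1-en-2-yl)-3-[(3-methylbutanoyl)oxy]-2,3-dihydro-1-benzofuran-5-yl]ethyl 3-methylbut-2-enoate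
Product: 23 (1S)-1-[(2R,3R)-2-(3-hydroxyprop-1-en-2-yl)-3-[(3-methylbutanoyl)oxy]-2,3-dihydro-1-benzofuran-5-yl]ethyl 3-methylbut-2-enoate
Conditions: HF·pyridine, pyridine, THF, 0 °C → rt
Reagents that add atoms: none
Why: Buffered fluoride desilylation frees the primary allylic alcohol and leaves both esters in place.

Step 17
Reactants: 23 (1S)-1-[(2R,3R)-2-(3-hydroxyprop-1-en-2-yl)-3-[(3-methylbutanoyl)oxy]-2,3-dihydro-1-benzofuran-5-yl]ethyl 3-methylbut-2-enoate
Product: 24 (1S)-1-[(2R,3R)-3-[(3-methylbutanoyl)oxy]-2-(3-oxoprop-1-en-2-yl)-2,3-dihydro-1-benzofuran-5-yl]ethyl 3-methylbut-2-enoate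
Conditions: MnO2 (excess), CH2Cl2, rt
Reagents that add atoms: none
Why: Allylic oxidation with MnO2 converts the primary allylic alcohol into the α-methylene aldehyde under neutral conditions, giving the target.

## Compound list

1 | 1-(3-bromo-4-fluorophenyl)ethan-1-one | CC(=O)c1ccc(F)c(Br)c1 | starting material
2 | 2-(3-bromo-4-fluorophenyl)-2-methyl-1,3-dioxolane | CC1(OCCO1)c1ccc(F)c(Br)c1 | intermediate
3 | [2-fluoro-5-(2-methyl-1,3-dioxolan-2-yl)phenyl]magnesium chloride (LiCl complex, formed in situ) | CC1(OCCO1)c1ccc(F)c([Mg]Cl)c1 | intermediate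
4 | 2-fluoro-5-(2-methyl-1,3-dioxolan-2-yl)benzaldehyde | CC1(OCCO1)c1ccc(F)c(C=O)c1 | intermediate
5 | prop-2-en-1-ol (allyl alcohol) | C=CCO | starting material
6 | 3-(methoxymethoxy)prop-1-ene | C=CCOCOC | intermediate
7 | (Z)-[3-(methoxymethoxy)allyl]lithium (formed in situ) | [Li]C/C=C\OCOC | intermediate
8 | [(Z)-3-(methoxymethoxy)allyl]bis(isopinocampheyl)borane, Ipc groups from (+)-α-pinene (formed in situ) | COCO/C=C\CB([C@@H]1C[C@@H]2C[C@@H](C2(C)C)[C@H]1C)[C@@H]1C[C@@H]2C[C@@H](C2(C)C)[C@H]1C | intermediate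
9 | (1R,2R)-1-[2-fluoro-5-(2-methyl-1,3-dioxolan-2-yl)phenyl]-2-(methoxymethoxy)but-3-en-1-ol | C=C[C@@H](OCOC)[C@H](O)c1cc(C2(C)OCCO2)ccc1F | intermediate
10 | tert-butyl{[(1R,2R)-1-[2-fluoro-5-(2-methyl-1,3-dioxolan-2-yl)phenyl]-2-(methoxymethoxy)but-3-en-1-yl]oxy}dimethylsilane | C=C[C@@H](OCOC)[C@H](O[Si](C)(C)C(C)(C)C)c1cc(C2(C)OCCO2)ccc1F | intermediate
11 | 9-[(3R,4R)-4-{[tert-butyl(dimethyl)silyl]oxy}-4-[2-fluoro-5-(2-methyl-1,3-dioxolan-2-yl)phenyl]-3-(methoxymethoxy)butyl]-9-borabicyclo[3.3.1]nonane (formed in situ) | B1(CC[C@@H](OCOC)[C@H](O[Si](C)(C)C(C)(C)C)c2cc(C3(C)OCCO3)ccc2F)C2CCCC1CCC2 | intermediate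
12 | (3R,4R)-4-{[tert-butyl(dimethyl)silyl]oxy}-4-[2-fluoro-5-(2-methyl-1,3-dioxolan-2-yl)phenyl]-3-(methoxymethoxy)butan-1-ol | OCC[C@@H](OCOC)[C@H](O[Si](C)(C)C(C)(C)C)c1cc(C2(C)OCCO2)ccc1F | intermediate
13 | (3R,4R)-4-{[tert-butyl(dimethyl)silyl]oxy}-4-[2-fluoro-5-(2-methyl-1,3-dioxolan-2-yl)phenyl]-3-(methoxymethoxy)butanal | O=CC[C@@H](OCOC)[C@H](O[Si](C)(C)C(C)(C)C)c1cc(C2(C)OCCO2)ccc1F | intermediate
14 | (3R,4R)-4-{[tert-butyl(dimethyl)silyl]oxy}-2-[(dimethylamino)methyl]-4-[2-fluoro-5-(2-methyl-1,3-dioxolan-2-yl)phenyl]-3-(methoxymethoxy)butanal (Mannich base, C2 epimers, formed in situ) | CN(C)CC(C=O)[C@@H](OCOC)[C@H](O[Si](C)(C)C(C)(C)C)c1cc(C2(C)OCCO2)ccc1F | intermediate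
15 | (3R,4R)-4-{[tert-butyl(dimethyl)silyl]oxy}-4-[2-fluoro-5-(2-methyl-1,3-dioxolan-2-yl)phenyl]-3-(methoxymethoxy)-2-methylidenebutanal | C=C(C=O)[C@@H](OCOC)[C@H](O[Si](C)(C)C(C)(C)C)c1cc(C2(C)OCCO2)ccc1F | intermediate
16 | (3R,4R)-4-{[tert-butyl(dimethyl)silyl]oxy}-4-[2-fluoro-5-(2-methyl-1,3-dioxolan-2-yl)phenyl]-3-(methoxymethoxy)-2-methylidenebutan-1-ol | C=C(CO)[C@@H](OCOC)[C@H](O[Si](C)(C)C(C)(C)C)c1cc(C2(C)OCCO2)ccc1F | intermediate
17 | 1-{4-fluoro-3-[(1R,2R)-1,2-dihydroxy-3-(hydroxymethyl)but-3-en-1-yl]phenyl}ethan-1-one | C=C(CO)[C@@H](O)[C@H](O)c1cc(C(C)=O)ccc1F | intermediate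
18 | 1-[(2R,3R)-3-hydroxy-2-(3-hydroxyprop-1-en-2-yl)-2,3-dihydro-1-benzofuran-5-yl]ethan-1-one | C=C(CO)[C@H]1Oc2ccc(C(C)=O)cc2[C@H]1O | intermediate
19 | 1-[(2R,3R)-2-(3-{[tert-butyl(dimethyl)silyl]oxy}prop-1-en-2-yl)-3-hydroxy-2,3-dihydro-1-benzofuran-5-yl]ethan-1-one | C=C(CO[Si](C)(C)C(C)(C)C)[C@H]1Oc2ccc(C(C)=O)cc2[C@H]1O | intermediate
20 | (2R,3R)-5-acetyl-2-(3-{[tert-butyl(dimethyl)silyl]oxy}prop-1-en-2-yl)-2,3-dihydro-1-benzofuran-3-yl 3-methylbutanoate | C=C(CO[Si](C)(C)C(C)(C)C)[C@H]1Oc2ccc(C(C)=O)cc2[C@H]1OC(=O)CC(C)C | intermediate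
21 | (2R,3R)-2-(3-{[tert-butyl(dimethyl)silyl]oxy}prop-1-en-2-yl)-5-[(1S)-1-hydroxyethyl]-2,3-dihydro-1-benzofuran-3-yl 3-methylbutanoate | C=C(CO[Si](C)(C)C(C)(C)C)[C@H]1Oc2ccc([C@H](C)O)cc2[C@H]1OC(=O)CC(C)C | intermediate
22 | (1S)-1-[(2R,3R)-2-(3-{[tert-butyl(dimethyl)silyl]oxy}prop-1-en-2-yl)-3-[(3-methylbutanoyl)oxy]-2,3-dihydro-1-benzofuran-5-yl]ethyl 3-methylbut-2-enoate | C=C(CO[Si](C)(C)C(C)(C)C)[C@H]1Oc2ccc([C@H](C)OC(=O)C=C(C)C)cc2[C@H]1OC(=O)CC(C)C | intermediate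
23 | (1S)-1-[(2R,3R)-2-(3-hydroxyprop-1-en-2-yl)-3-[(3-methylbutanoyl)oxy]-2,3-dihydro-1-benzofuran-5-yl]ethyl 3-methylbut-2-enoate | C=C(CO)[C@H]1Oc2ccc([C@H](C)OC(=O)C=C(C)C)cc2[C@H]1OC(=O)CC(C)C | intermediate
24 | (1S)-1-[(2R,3R)-3-[(3-methylbutanoyl)oxy]-2-(3-oxoprop-1-en-2-yl)-2,3-dihydro-1-benzofuran-5-yl]ethyl 3-methylbut-2-enoate | C=C(C=O)[C@H]1Oc2ccc([C@H](C)OC(=O)C=C(C)C)cc2[C@H]1OC(=O)CC(C)C | target

## Step count and weak points

Total steps: 17. Longest linear sequence: 16 steps (1 → 24 through steps 1, 2 and 4–17); step 3 is a one-step side branch.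

**Step 4 (alkoxyallylboration).** The multi-component, moisture-sensitive borane chemistry may give lower ee or dr with this ortho-substituted aldehyde. The fallback sets out from 4 and comes back at 17. Aldehyde 4 is combined with commercial 1,3-bis(tert-butyldimethylsilyloxy)propan-2-one in a direct syn-selective organocatalytic aldol (O-tert-butyl-D-threonine 20 mol%, 5-methyl-1H-tetrazole, NMP, 4 °C; Z-enamine, Si-face attack). This gives (3S,4R)-1,3-bis{[tert-butyl(dimethyl)silyl]oxy}-4-[2-fluoro-5-(2-methyl-1,3-dioxolan-2-yl)phenyl]-4-hydroxybutan-2-one F1, which already carries the C(=O)CH2O unit. Silylation (TBSOTf, 2,6-lutidine, CH2Cl2, −78 °C) gives the tris-silyl ether ketone F2. Wittig methylenation (Ph3PCH3Br, KHMDS, THF, −78 → 0 °C) gives the (1R,2R)-3-methylidenebutane-1,2,4-triol tris-silyl ether F3. The acid conditions of step 10 then remove the three silyl groups and the ketal to give 17, by-passing steps 5–9.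

**Step 11 (SNAr ring closure).** The triol could give some seven-membered ether through the primary alkoxide or intermolecular etherification. The fallback sets out from 17 and comes back at 19. The primary allylic hydroxyl is silylated first (TBSCl, imidazole, CH2Cl2, −20 °C) to give 1-{3-[(1R,2R)-3-({[tert-butyl(dimethyl)silyl]oxy}methyl)-1,2-dihydroxybut-3-en-1-yl]-4-fluorophenyl}ethan-1-one F4. The ring is then closed (KOtBu, THF, 0 °C), where only the C2 alkoxide can reach the C–F carbon, leading straight to 19.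

**Step 15 (senecioate formation).** Activated 3-methylbut-2-enoic acid can deconjugate to the 3-methylbut-3-enoate or stall as the N-acylurea. The fallback sets out from 21 and comes back at 22. Alcohol 21 is acylated with diethylphosphonoacetic acid (DCC, 4-(dimethylamino)pyridine, CH2Cl2) to give (2R,3R)-2-(3-{[tert-butyl(dimethyl)silyl]oxy}prop-1-en-2-yl)-5-[(1S)-1-{[(diethoxyphosphoryl)acetyl]oxy}ethyl]-2,3-dihydro-1-benzofuran-3-yl 3-methylbutanoate F5. Horner–Wadsworth–Emmons olefination with acetone (NaH, THF, 0 °C → rt) then builds the 3-methylbut-2-enoate in place, giving 22.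

Further compounds

F1 | step 4 | (3S,4R)-1,3-bis{[tert-butyl(dimethyl)silyl]oxy}-4-[2-fluoro-5-(2-methyl-1,3-dioxolan-2-yl)phenyl]-4-hydroxybutan-2-one | CC(C)(C)[Si](C)(C)OCC(=O)[C@@H](O[Si](C)(C)C(C)(C)C)[C@H](O)c1cc(C2(C)OCCO2)ccc1F
F2 | step 4 | (3S,4R)-1,3,4-tris{[tert-butyl(dimethyl)silyl]oxy}-4-[2-fluoro-5-(2-methyl-1,3-dioxolan-2-yl)phenyl]butan-2-one | CC(C)(C)[Si](C)(C)OCC(=O)[C@@H](O[Si](C)(C)C(C)(C)C)[C@H](O[Si](C)(C)C(C)(C)C)c1cc(C2(C)OCCO2)ccc1F
F3 | step 4 | (1R,2R)-1-[2-fluoro-5-(2-methyl-1,3-dioxolan-2-yl)phenyl]-3-methylidenebutane-1,2,4-triol tris(tert-butyldimethylsilyl) ether | C=C(CO[Si](C)(C)C(C)(C)C)[C@@H](O[Si](C)(C)C(C)(C)C)[C@H](O[Si](C)(C)C(C)(C)C)c1cc(C2(C)OCCO2)ccc1F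
F4 | step 11 | 1-{3-[(1R,2R)-3-({[tert-butyl(dimethyl)silyl]oxy}methyl)-1,2-dihydroxybut-3-en-1-yl]-4-fluorophenyl}ethan-1-one | C=C(CO[Si](C)(C)C(C)(C)C)[C@@H](O)[C@H](O)c1cc(C(C)=O)ccc1F
F5 | step 15 | (2R,3R)-2-(3-{[tert-butyl(dimethyl)silyl]oxy}prop-1-en-2-yl)-5-[(1S)-1-{[(diethoxyphosphoryl)acetyl]oxy}ethyl]-2,3-dihydro-1-benzofuran-3-yl 3-methylbutanoate | C=C(CO[Si](C)(C)C(C)(C)C)[C@H]1Oc2ccc([C@H](C)OC(=O)CP(=O)(OCC)OCC)cc2[C@H]1OC(=O)CC(C)C
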